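Intermediate B was the pool I reckoned on, in two flasks charged alike and read at different times.

| setting | north-east | south-east |
|---|---|---|
| substrate | 0.068 M | 0.068 M |
| time | 6.0 h | 8.0 h |

- which of these there is most of at the end, counted by the substrate in it, north-east (intermediate B / intermediate C / intermediate A / target)
- which of these there is most of at the end, counted by the substrate in it, south-east (intermediate B / intermediate C / intermediate A / target)
- final amount of the leader among these, as a percentage of the substrate charged, in north-east
- final amount of the leader among these, as a percentage of the substrate charged, in south-east

    intermediate C → target (k1 = 0.212 /h)
    substrate ⇌ dormant form (K2 = 16.6, k2 = 0.131 /h)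
    intermediate A → intermediate B (k3 = 0.414 /h)
    target ⇌ isomer of the product (K4 = 0.143, k4 = 0.948 /h)
    intermediate B → intermediate C (k5 = 0.143 /h)
    substrate → intermediate A (k6 = 0.862 /h)

Substrate left for intermediate A at 0.862 /h and for the dormant form at 0.131 /h. The way back from the dormant form ran at 0.00789 /h, and I dropped it because it was far slower than the way in. That gave substrate a lifetime τ of 1.01 h and sent a share s of 86.8 % down the chain. I treated τ as a delay, then followed A going to B at 0.414 /h and B going to intermediate C at 0.143 /h, the smallest constant of the chain.

The quantity I carried was the crest time of B, t_c, the moment its feed from A equals its drain into C, reckoned as τ plus the logarithm of the ratio of those two constants over their difference: 4.93 h. Both readings came later than that, so I expected B to be falling in both flasks.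

I reckoned A at 11.0 % north-east and 4.80 % south-east. As a bound, I gave C and the target each the whole of what had passed B. That put intermediate B ahead north-east at 48.2 %, and intermediate B ahead south-east at 41.5 %.

The forecast named intermediate B at 47.2 % north-east and intermediate B at 41.5 % south-east, saying “material piles up in intermediate B”; its north-east figure differs from mine.

North-east gave intermediate B at 47.1 %. South-east gave intermediate B at 41.3 %.

At 8.00 h in south-east, B was being made at 0.391 of the rate at which it was used up, a falling pool at a reading later than the t_c of 4.93 h. The neighbour, the same south-east flask read at 5.0 h, close to t_c, held 47.7 % of B, more than the 45.5 % at 4.00 h. Left until 20 h, that flask held 9.33 % of B, and its leader was target.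

The constants used here come from no measurement; no experiment stands behind them.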